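The disconnection on which everything rests is the O–C10 bond of the 3(2H)-furanone. This ring (O, C3, C2, C1, C10), whose ether oxygen sits on the fully substituted C10 next to the C1 ketone, can be read as the trace of the C3 oxygen having displaced the oxirane oxygen from C10 of a 1,10-epoxygermacranolide. In one operation the key step forms O–C10 with inversion, closes the five-membered dienol ether ring and leaves the C1 hydroxyl for later oxidation. Its precursor is the ten-membered (1R,10R)-1,10-epoxy-3-oxo-4Z-germacranolide 29 with the 8-methacrylate, the methylene lactone and a C15 silyl ether in place, built from a chiral butenolide and a dithiane and closed at C3–C4 by CrCl2/NiCl2 coupling.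

Key step: step 22

Remark: atoms carry germacrane numbers (C1–C15) throughout, PMB is 4-methoxybenzyl and TBS is tert-butyldimethylsilyl; the ring-closure product 27 is carried as both C3 epimers because that centre becomes a ketone in step 20.

Step 1
Reactants: 1 4-methylpent-3-en-1-ol
Product: 2 PMB ether of 1
Conditions: NaH, 4-methoxybenzyl chloride, Bu4NI (cat.), THF/DMF, 0 °C → rt
Reagents that add atoms: 4-methoxybenzyl chloride, COc1ccc(CCl)cc1
Why: Williamson ether synthesis on the primary alkoxide should give a C3 protecting group that tolerates organolithium, hydride, fluoride and mercury reagents and is later removed oxidatively; no stereocentre is involved.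

Step 2
Reactants: 2 PMB ether of 1
Product: 3 (E)-5-[(4-methoxybenzyl)oxy]-2-methylpent-2-en-1-ol
Conditions: SeO2 (cat.), t-BuOOH, salicylic acid (cat.), CH2Cl2, rt
Reagents that add atoms: tert-butyl hydroperoxide, CC(C)(C)OO
Why: Sharpless–Umbreit allylic oxidation (ene reaction, then [2,3]-sigmatropic shift) is known to hydroxylate the methyl group trans to the chain of a gem-dimethyl alkene, which should fix the E geometry of C1=C10 with C9 as the carbinol carbon.

Step 3
Reactants: 3 (E)-allylic alcohol
Product: 4 (E)-allylic bromide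
Conditions: CBr4, PPh3, CH2Cl2, 0 °C
Reagents that add atoms: carbon tetrabromide, BrC(Br)(Br)Br
Why: Appel bromination displaces the oxyphosphonium ion of the primary allylic alcohol by SN2 and should leave the position and geometry of the alkene untouched.

Step 4
Reactants: 5 1,3-dithiane; 4 (E)-allylic bromide
Product: 7 2-{(E)-5-[(4-methoxybenzyl)oxy]-2-methylpent-2-en-1-yl}-1,3-dithiane, via 2-lithio-1,3-dithiane 6 (not isolated)
Conditions: n-BuLi, THF, −30 °C; then 4, −78 → 0 °C
Reagents that add atoms: none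
Why: Corey–Seebach alkylation: the soft dithiane anion should attack the primary allylic bromide directly at C9, which joins the future C8 carbonyl carbon to C9 without the regiochemical ambiguity of allyl-metal additions and keeps the E alkene.

Step 5
Reactants: 8 (S)-5-(hydroxymethyl)furan-2(5H)-one
Product: 9 (S)-5-{[(tert-butyldimethylsilyl)oxy]methyl}furan-2(5H)-one
Conditions: TBSCl, imidazole, CH2Cl2, 0 °C → rt
Reagents that add atoms: tert-butyldimethylsilyl chloride, CC(C)(C)[Si](C)(C)Cl
Why: Routine silylation of the primary alcohol gives a bulky, base-stable ether that shields one face in the next step; the C6 stereocentre is taken unchanged from the chiral pool.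

Step 6
Reactants: 7 allyl dithiane; 9 silylated butenolide
Product: 11 (4S,5S)-trans-lactone bearing the dithiane at C7 and CH2OTBS at C6, via lithiated dithiane 10 (not isolated)
Conditions: n-BuLi, THF, −30 °C; HMPA, −78 °C; then 9; AcOH
Reagents that add atoms: none
Why: Conjugate (Michael) addition of a 2-lithio-1,3-dithiane, steered to 1,4-attack by HMPA, is established for 5-substituted butenolides and should occur anti to the C6 silyloxymethyl group, so C7 is set trans to C6 by substrate control while C8 arrives as a masked ketone.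

Step 7
Reactants: 11 silyl ether lactone
Product: 12 C5 alcohol
Conditions: HF·pyridine, pyridine, THF, 0 °C → rt
Reagents that add atoms: none
Why: Fluoride cleavage of the primary silyl ether should free the C5 hydroxyl without touching the lactone, the dithiane or the PMB ether.

Step 8
Reactants: 12 C5 alcohol
Product: 13 C5 aldehyde
Conditions: SO3·pyridine, DMSO, i-Pr2NEt, CH2Cl2, 0 °C
Reagents that add atoms: none
Why: Parikh–Doering oxidation gives the aldehyde under conditions that leave thioacetals alone and are mild enough not to epimerise the α-acyloxy centre C6.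

Step 9
Reactants: 13 C5 aldehyde
Product: 14 (E)-enal (C4 and C15 added)
Conditions: Ph3P=CHCHO, toluene, 50 °C
Reagents that add atoms: (triphenylphosphoranylidene)acetaldehyde, O=CC=P(c1ccccc1)(c1ccccc1)c1ccccc1
Why: Wittig olefination with the stabilised formyl ylide should give the E enal, as is usual for stabilised ylides.

Step 10
Reactants: 14 (E)-enal
Product: 15 (Z)-2-iodoenal
Conditions: I2, DMAP (cat.), pyridine, CH2Cl2, 0 °C → rt, dark
Reagents that add atoms: iodine, II
Why: Johnson-type α-iodination (conjugate addition of the amine, iodination of the enolate, E1cB loss of the amine) should place iodine on C4 and return the more stable geometry with the formyl group trans to C6, that is the Z alkene with iodine cis to C6, as needed for the later ring closure.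

Step 11
Reactants: 15 (Z)-2-iodoenal
Product: 16 (Z)-iodoallylic alcohol
Conditions: NaBH4, CeCl3·7H2O, MeOH, −40 °C
Reagents that add atoms: none
Why: Luche 1,2-reduction should convert the aldehyde into the C15 alcohol without conjugate reduction, lactone reduction or loss of iodine.

Step 12
Reactants: 16 (Z)-iodoallylic alcohol
Product: 17 C15 TBS ether
Conditions: TBSCl, imidazole, DMF, 0 °C → rt
Reagents that add atoms: tert-butyldimethylsilyl chloride, CC(C)(C)[Si](C)(C)Cl
Why: Silylation masks the C15 hydroxyl until the last step so that it can be neither acylated nor oxidised on the way.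

Step 13
Reactants: 17 C15 TBS ether
Product: 18 C8 ketone
Conditions: Hg(ClO4)2·3H2O, CaCO3, THF/H2O, 0 °C
Reagents that add atoms: water, O
Why: Thiophilic divalent mercury hydrolyses the dithiane within minutes under carbonate buffering (Corey–Seebach unmasking), which should release the β,γ-unsaturated ketone without alkene migration or β-elimination of the lactone oxygen.

Step 14
Reactants: 18 C8 ketone
Product: 19 (8R)-alcohol
Conditions: (S)-2-methyl-CBS-oxazaborolidine (cat.), catecholborane, CH2Cl2, −78 °C; MeOH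
Reagents that add atoms: none
Why: Corey–Bakshi–Shibata reduction with the ring-branched C7 as the large and C9H2 as the small substituent should give the (8R) alcohol, the same face that Felkin–Anh attack anti to the C7–C6 bond prefers, so reagent and substrate control reinforce each other.

Step 15
Reactants: 19 (8R)-alcohol
Product: 22 α-methylene lactone alcohol, via Mannich base 20 (not isolated), via trimethylammonium iodide 21 (not isolated)
Conditions: LiN(SiMe3)2 (2.3 equiv), THF, −78 °C; CH2=NMe2 I, −78 °C → rt; then MeI, MeOH, rt; NaHCO3 aq.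
Reagents that add atoms: N,N-dimethylmethyleneiminium iodide (Eschenmoser's salt), C[N+](C)=C.[I-]
Why: α-Methylenation by Mannich reaction of the lactone enolate (the C8 hydroxyl rides along as its alkoxide) followed by quaternisation and Hofmann-type elimination should install C13 before any ketone or acrylate is present, and the transient C11 centre becomes trigonal.

Step 16
Reactants: 22 α-methylene lactone alcohol; 23 methacrylic anhydride
Product: 24 C8 methacrylate
Conditions: Et3N, DMAP (cat.), CH2Cl2, 0 °C → rt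
Reagents that add atoms: none
Why: DMAP-catalysed acylation of the secondary alcohol should give the ester with retention at C8 because the C8–O bond is not broken.

Step 17
Reactants: 24 C8 methacrylate
Product: 25 C3 alcohol
Conditions: DDQ, CH2Cl2/pH 7 buffer, 0 °C
Reagents that add atoms: none
Why: Oxidative PMB cleavage (hydride abstraction by DDQ, hydrolysis of the oxocarbenium ion) should free the C3 hydroxyl while the silyl ether, both acrylate units and the iodoalkene stay intact.

Step 18
Reactants: 25 C3 alcohol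
Product: 26 C3 aldehyde
Conditions: Dess–Martin periodinane, NaHCO3, CH2Cl2, 0 °C
Reagents that add atoms: none
Why: Buffered Dess–Martin oxidation should give the β,γ-unsaturated aldehyde without moving C1=C10 into conjugation; it is used at once.

Step 19
Reactants: 26 C3 aldehyde
Product: 27 ten-membered allylic alcohol (both C3 epimers)
Conditions: CrCl2, NiCl2 (cat.), DMSO/THF, rt, slow addition, high dilution
Reagents that add atoms: none
Why: Intramolecular Nozaki–Hiyama–Kishi reaction: nickel inserts into the C4–I bond, transmetalation gives an alkenylchromium species that adds only to the aldehyde with retention of the Z alkene, closing the ring at C3–C4; the new C3 carbinol needs no control because it is oxidised next.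

Step 20
Reactants: 27 ten-membered allylic alcohol
Product: 28 3-oxo-1(10)E,4Z-dienolide
Conditions: Dess–Martin periodinane, NaHCO3, CH2Cl2, 0 °C
Reagents that add atoms: none
Why: Dess–Martin oxidation of the allylic alcohol converges both C3 epimers on one enone and at the same time makes C4=C5 electron-poor.

Step 21
Reactants: 28 3-oxo-1(10)E,4Z-dienolide
Product: 29 (1R,10R)-1,10-epoxy-3-oxo-4Z-germacranolide
Conditions: mCPBA, NaHCO3, CH2Cl2, −20 → 0 °C
Reagents that add atoms: 3-chloroperoxybenzoic acid, OOC(=O)c1cccc(Cl)c1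
Why: Prilezhaev epoxidation is expected to touch only the electron-rich trisubstituted C1=C10 alkene and to deliver oxygen syn to the outer face of the ring conformer that holds C14 on the β face, which would set C1 and C10 together as (1R,10R), an outcome that has to be confirmed; the epoxy ketone is taken on without chromatography.

Step 22
Reactants: 29 (1R,10R)-1,10-epoxy-3-oxo-4Z-germacranolide
Product: 30 (1R,10S)-3,10-epoxy-1-hydroxy-2,4Z-diene
Conditions: Sc(OSO2CF3)3 (10 mol %), 2,6-di-tert-butyl-4-methylpyridine, 4 Å MS, CH2Cl2, −40 → 0 °C; Et3N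
Reagents that add atoms: none
Why: Sc(OSO2CF3)3 binds the oxirane oxygen and the C10–O bond stretches at the tertiary centre; a lone pair of the C3 carbonyl oxygen then attacks C10 from the side opposite the leaving oxygen, giving a 2-alkenyl cyclic oxocarbenium ion that loses a C2 proton to the hindered pyridine, so the enol ether and the free C1 hydroxyl appear together. The closest known reaction type is the acid-catalysed cyclisation of β,γ-epoxy ketones to 3-hydroxy-2,3-dihydrofurans (first stage of the classical furan synthesis from such ketones), together with the transannular opening of germacranolide epoxides by neighbouring oxygen functions. The ring O–C3–C2–C1–C10 closes in the 5-endo-tet mode, which is feasible because bond breaking at tertiary C10 runs ahead of bond making. C10 is the stereocentre written in this step and it is controlled by the (10R) oxirane carbon through inversion to (10S), while C1 keeps its C–O bond and stays (1R). The step needs opening at C10 instead of C1 and oxygen instead of carbon participation: the first is secured by the tertiary carbon and by the fact that attack at C1 would make a four-membered ring, the second by the electron-poor enone alkene C4=C5. Proton loss from C14 or C9 and ionisation of the new allylic C1 hydroxyl are held back by low temperature, the non-nucleophilic base and quenching with Et3N.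

Step 23
Reactants: 30 (1R,10S)-3,10-epoxy-1-hydroxy-2,4Z-diene
Product: 31 15-O-TBS furanone
Conditions: MnO2, CH2Cl2, rt
Reagents that add atoms: none
Why: MnO2 oxidises the allylic, enol-ether-activated C1 alcohol under neutral conditions to the vinylogous ester, which should stabilise the acid-labile dienol ether as the 3(2H)-furanone without touching C10.

Step 24
Reactants: 31 15-O-TBS furanone
Product: 32 target CNP0180483.4
Conditions: HF·pyridine, pyridine, THF, 0 °C
Reagents that add atoms: none
Why: Buffered fluoride cleavage of the primary allylic silyl ether should release the C15 hydroxyl without harming the methylene lactone, the methacrylate or the furanone.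

Compound list
1 | 4-methylpent-3-en-1-ol | CC(C)=CCCO | starting material
2 | 1-methoxy-4-{[(4-methylpent-3-en-1-yl)oxy]methyl}benzene | CC(C)=CCCOCc1ccc(OC)cc1 | intermediate
3 | (E)-5-[(4-methoxybenzyl)oxy]-2-methylpent-2-en-1-ol | OC/C(C)=C/CCOCc1ccc(OC)cc1 | intermediate
4 | 1-({[(E)-5-bromo-4-methylpent-3-en-1-yl]oxy}methyl)-4-methoxybenzene | BrC/C(C)=C/CCOCc1ccc(OC)cc1 | intermediate
5 | 1,3-dithiane | C1CSCSC1 | starting material
6 | 2-lithio-1,3-dithiane | [Li]C1SCCCS1 | intermediate
7 | 2-{(E)-5-[(4-methoxybenzyl)oxy]-2-methylpent-2-en-1-yl}-1,3-dithiane | S1CCCSC1C/C(C)=C/CCOCc1ccc(OC)cc1 | intermediate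
8 | (S)-5-(hydroxymethyl)furan-2(5H)-one | OC[C@H]1OC(=O)C=C1 | starting material
9 | (S)-5-{[(tert-butyldimethylsilyl)oxy]methyl}furan-2(5H)-one | CC(C)(C)[Si](C)(C)OC[C@H]1OC(=O)C=C1 | intermediate
10 | 2-lithio derivative of 7 | [Li]C1(C/C(C)=C/CCOCc2ccc(OC)cc2)SCCCS1 | intermediate
11 | (4S,5S)-5-{[(tert-butyldimethylsilyl)oxy]methyl}-4-(2-{(E)-5-[(4-methoxybenzyl)oxy]-2-methylpent-2-en-1-yl}-1,3-dithian-2-yl)dihydrofuran-2(3H)-one | O=C1C[C@H](C2(C/C(C)=C/CCOCc3ccc(OC)cc3)SCCCS2)[C@@H](CO[Si](C)(C)C(C)(C)C)O1 | intermediate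
12 | (4S,5S)-5-(hydroxymethyl)-4-(2-{(E)-5-[(4-methoxybenzyl)oxy]-2-methylpent-2-en-1-yl}-1,3-dithian-2-yl)dihydrofuran-2(3H)-one | O=C1C[C@H](C2(C/C(C)=C/CCOCc3ccc(OC)cc3)SCCCS2)[C@@H](CO)O1 | intermediate
13 | (2S,3S)-3-(2-{(E)-5-[(4-methoxybenzyl)oxy]-2-methylpent-2-en-1-yl}-1,3-dithian-2-yl)-5-oxotetrahydrofuran-2-carbaldehyde | O=C1C[C@H](C2(C/C(C)=C/CCOCc3ccc(OC)cc3)SCCCS2)[C@@H](C=O)O1 | intermediate
14 | (E)-3-[(2R,3S)-3-(2-{(E)-5-[(4-methoxybenzyl)oxy]-2-methylpent-2-en-1-yl}-1,3-dithian-2-yl)-5-oxotetrahydrofuran-2-yl]prop-2-enal | O=C1C[C@H](C2(C/C(C)=C/CCOCc3ccc(OC)cc3)SCCCS2)[C@@H](/C=C/C=O)O1 | intermediate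
15 | (Z)-2-iodo-3-[(2S,3S)-3-(2-{(E)-5-[(4-methoxybenzyl)oxy]-2-methylpent-2-en-1-yl}-1,3-dithian-2-yl)-5-oxotetrahydrofuran-2-yl]prop-2-enal | O=C1C[C@H](C2(C/C(C)=C/CCOCc3ccc(OC)cc3)SCCCS2)[C@@H](/C=C(\I)C=O)O1 | intermediate
16 | (4S,5S)-5-[(Z)-3-hydroxy-2-iodoprop-1-en-1-yl]-4-(2-{(E)-5-[(4-methoxybenzyl)oxy]-2-methylpent-2-en-1-yl}-1,3-dithian-2-yl)dihydrofuran-2(3H)-one | O=C1C[C@H](C2(C/C(C)=C/CCOCc3ccc(OC)cc3)SCCCS2)[C@@H](/C=C(\I)CO)O1 | intermediate
17 | (4S,5S)-5-{(Z)-3-[(tert-butyldimethylsilyl)oxy]-2-iodoprop-1-en-1-yl}-4-(2-{(E)-5-[(4-methoxybenzyl)oxy]-2-methylpent-2-en-1-yl}-1,3-dithian-2-yl)dihydrofuran-2(3H)-one | O=C1C[C@H](C2(C/C(C)=C/CCOCc3ccc(OC)cc3)SCCCS2)[C@@H](/C=C(\I)CO[Si](C)(C)C(C)(C)C)O1 | intermediate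
18 | (4S,5S)-5-{(Z)-3-[(tert-butyldimethylsilyl)oxy]-2-iodoprop-1-en-1-yl}-4-{(E)-6-[(4-methoxybenzyl)oxy]-3-methylhex-3-enoyl}dihydrofuran-2(3H)-one | O=C1C[C@H](C(=O)C/C(C)=C/CCOCc2ccc(OC)cc2)[C@@H](/C=C(\I)CO[Si](C)(C)C(C)(C)C)O1 | intermediate
19 | (4R,5S)-5-{(Z)-3-[(tert-butyldimethylsilyl)oxy]-2-iodoprop-1-en-1-yl}-4-{(1R,3E)-1-hydroxy-6-[(4-methoxybenzyl)oxy]-3-methylhex-3-en-1-yl}dihydrofuran-2(3H)-one | O=C1C[C@H]([C@H](O)C/C(C)=C/CCOCc2ccc(OC)cc2)[C@@H](/C=C(\I)CO[Si](C)(C)C(C)(C)C)O1 | intermediate
20 | 3-[(dimethylamino)methyl] derivative of 19 (Mannich base, C11 configuration not assigned) | O=C1C(CN(C)C)[C@H]([C@H](O)C/C(C)=C/CCOCc2ccc(OC)cc2)[C@@H](/C=C(\I)CO[Si](C)(C)C(C)(C)C)O1 | intermediate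
21 | trimethylammonium iodide formed from 20 | O=C1C(C[N+](C)(C)C)[C@H]([C@H](O)C/C(C)=C/CCOCc2ccc(OC)cc2)[C@@H](/C=C(\I)CO[Si](C)(C)C(C)(C)C)O1.[I-] | intermediate
22 | (4R,5S)-5-{(Z)-3-[(tert-butyldimethylsilyl)oxy]-2-iodoprop-1-en-1-yl}-4-{(1R,3E)-1-hydroxy-6-[(4-methoxybenzyl)oxy]-3-methylhex-3-en-1-yl}-3-methylidenedihydrofuran-2(3H)-one | O=C1C(=C)[C@H]([C@H](O)C/C(C)=C/CCOCc2ccc(OC)cc2)[C@@H](/C=C(\I)CO[Si](C)(C)C(C)(C)C)O1 | intermediate
23 | methacrylic anhydride | CC(=C)C(=O)OC(=O)C(C)=C | starting material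
24 | (1R,3E)-1-[(2S,3R)-2-{(Z)-3-[(tert-butyldimethylsilyl)oxy]-2-iodoprop-1-en-1-yl}-4-methylidene-5-oxotetrahydrofuran-3-yl]-6-[(4-methoxybenzyl)oxy]-3-methylhex-3-en-1-yl 2-methylprop-2-enoate | O=C1C(=C)[C@H]([C@H](OC(=O)C(C)=C)C/C(C)=C/CCOCc2ccc(OC)cc2)[C@@H](/C=C(\I)CO[Si](C)(C)C(C)(C)C)O1 | intermediate
25 | (1R,3E)-1-[(2S,3R)-2-{(Z)-3-[(tert-butyldimethylsilyl)oxy]-2-iodoprop-1-en-1-yl}-4-methylidene-5-oxotetrahydrofuran-3-yl]-6-hydroxy-3-methylhex-3-en-1-yl 2-methylprop-2-enoate | O=C1C(=C)[C@H]([C@H](OC(=O)C(C)=C)C/C(C)=C/CCO)[C@@H](/C=C(\I)CO[Si](C)(C)C(C)(C)C)O1 | intermediate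
26 | (1R,3E)-1-[(2S,3R)-2-{(Z)-3-[(tert-butyldimethylsilyl)oxy]-2-iodoprop-1-en-1-yl}-4-methylidene-5-oxotetrahydrofuran-3-yl]-3-methyl-6-oxohex-3-en-1-yl 2-methylprop-2-enoate | O=C1C(=C)[C@H]([C@H](OC(=O)C(C)=C)C/C(C)=C/CC=O)[C@@H](/C=C(\I)CO[Si](C)(C)C(C)(C)C)O1 | intermediate
27 | (6R,7R,8R)-15-[(tert-butyldimethylsilyl)oxy]-3-hydroxy-8-(methacryloyloxy)germacra-1(10)E,4Z,11(13)-trien-12,6-olide (both C3 epimers) | C=C(C)C(=O)O[C@@H]1C/C(C)=C/CC(O)/C(CO[Si](C)(C)C(C)(C)C)=C\[C@H]2OC(=O)C(=C)[C@@H]21 | intermediate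
28 | (6R,7R,8R)-15-[(tert-butyldimethylsilyl)oxy]-8-(methacryloyloxy)-3-oxogermacra-1(10)E,4Z,11(13)-trien-12,6-olide | C=C(C)C(=O)O[C@@H]1C/C(C)=C/CC(=O)/C(CO[Si](C)(C)C(C)(C)C)=C\[C@H]2OC(=O)C(=C)[C@@H]21 | intermediate
29 | (1R,6R,7R,8R,10R)-15-[(tert-butyldimethylsilyl)oxy]-1,10-epoxy-8-(methacryloyloxy)-3-oxogermacra-4Z,11(13)-dien-12,6-olide | C=C(C)C(=O)O[C@@H]1C[C@@]3(C)O[C@@H]3CC(=O)/C(CO[Si](C)(C)C(C)(C)C)=C\[C@H]2OC(=O)C(=C)[C@@H]21 | intermediate
30 | (1R,6R,7R,8R,10S)-15-[(tert-butyldimethylsilyl)oxy]-3,10-epoxy-1-hydroxy-8-(methacryloyloxy)germacra-2,4Z,11(13)-trien-12,6-olide | C=C(C)C(=O)O[C@@H]1C[C@]2(C)OC(=C[C@H]2O)/C(CO[Si](C)(C)C(C)(C)C)=C\[C@H]2OC(=O)C(=C)[C@@H]21 | intermediate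
31 | (6R,7R,8R,10S)-15-[(tert-butyldimethylsilyl)oxy]-3,10-epoxy-8-(methacryloyloxy)-1-oxogermacra-2,4Z,11(13)-trien-12,6-olide | C=C(C)C(=O)O[C@@H]1C[C@]2(C)OC(=CC2=O)/C(CO[Si](C)(C)C(C)(C)C)=C\[C@H]2OC(=O)C(=C)[C@@H]21 | intermediate
32 | (6R,7R,8R,10S)-3,10-epoxy-15-hydroxy-8-(methacryloyloxy)-1-oxogermacra-2,4Z,11(13)-trien-12,6-olide (CNP0180483.4) | C=C(C)C(=O)O[C@@H]1C[C@]2(C)OC(=CC2=O)/C(CO)=C\[C@H]2OC(=O)C(=C)[C@@H]21 | target

Total step count: 24. Longest linear sequence: 23 steps (steps 1–4 and 6–24, from 1 to 32).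

Steps most likely to fail

Step 22. The activated oxirane may lose a proton from C14 or C9 (allylic alcohol formation) or suffer a hydride shift before the carbonyl oxygen has bonded. The dienol ether product may also ionise at its allylic C1 hydroxyl under the acid. The fallback sets out from 29 and returns at 31, using a hydroxyl instead of the carbonyl oxygen as the nucleophile. NaBH4/CeCl3 should reduce the C3 ketone of 29 to the epoxy alcohols F1. Camphorsulfonic acid (cat., CH2Cl2) is expected to let the (3S) hydroxyl open the oxirane at C10 with inversion, the classical hydroxy–epoxide transannular etherification, giving the oxygen-bridged tetrahydrofuran F2. The (3R) epimer, which cannot bridge, would be separated, re-oxidised with Dess–Martin periodinane to 29 and recycled. Dess–Martin oxidation of the C1 hydroxyl should give the ketone F3. Me3SiOSO2CF3/Et3N can only enolise towards C2, because C10 is quaternary, and should give the silyl enol ether F4. Saegusa–Ito dehydrogenation with Pd(OAc)2 would then introduce C2=C3 and deliver 31.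

Step 19. Closure of the strained ten-membered ring may be slower than intermolecular coupling or protonation of the alkenylchromium species, so that oligomers or deiodinated material result. The fallback sets out from 25 and returns at 28, closing the same C3–C4 bond by an intramolecular Stille acylation. Hexamethylditin with Pd(PPh3)4 should convert the iodide into the alkenylstannane F5 with retention. Dess–Martin oxidation would give the aldehyde F6, and NaClO2/NaH2PO4/2-methylbut-2-ene the carboxylic acid F7. 1-Chloro-N,N,2-trimethylprop-1-en-1-amine should give the acid chloride F8 under neutral conditions. Pd2(dba)3 with tri(2-furyl)phosphine at high dilution would then couple the acid chloride with the stannane and give the enone 28 directly.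

Step 21. Peracid attack may occur on the other ring conformer and hence on the other alkene face, which would carry the wrong configuration through the inversion at C10. The fallback sets out from 27 and returns at 29, replacing conformational control by reagent control at the alcohol stage. Shi epoxidation of 27 would use the D-fructose-derived ketone 1,2:4,5-di-O-isopropylidene-β-D-erythro-hexo-2,3-diulo-2,6-pyranose with KHSO5 and K2CO3 in MeCN/dimethoxymethane/H2O at 0 °C. By analogy with the (R,R) epoxides this catalyst gives from E alkenes, it should afford the (1R,10R) epoxy alcohol F9, the same compound as F1. Buffered Dess–Martin oxidation would then give 29.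

Further compounds
F1 | step 22 | (1R,10R)-1,10-epoxy-3-hydroxy analogue of 29 (both C3 epimers) | C=C(C)C(=O)O[C@@H]1C[C@@]3(C)O[C@@H]3CC(O)/C(CO[Si](C)(C)C(C)(C)C)=C\[C@H]2OC(=O)C(=C)[C@@H]21
F2 | step 22 | (1R,3S,6R,7R,8R,10S)-15-[(tert-butyldimethylsilyl)oxy]-3,10-epoxy-1-hydroxy-8-(methacryloyloxy)germacra-4Z,11(13)-dien-12,6-olide | C=C(C)C(=O)O[C@@H]1C[C@]2(C)O[C@@H](C[C@H]2O)/C(CO[Si](C)(C)C(C)(C)C)=C\[C@H]2OC(=O)C(=C)[C@@H]21
F3 | step 22 | (3S,6R,7R,8R,10S)-15-[(tert-butyldimethylsilyl)oxy]-3,10-epoxy-8-(methacryloyloxy)-1-oxogermacra-4Z,11(13)-dien-12,6-olide | C=C(C)C(=O)O[C@@H]1C[C@]2(C)O[C@@H](CC2=O)/C(CO[Si](C)(C)C(C)(C)C)=C\[C@H]2OC(=O)C(=C)[C@@H]21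
F4 | step 22 | 1-(trimethylsilyloxy)-1-ene (silyl enol ether) of F3 | C=C(C)C(=O)O[C@@H]1C[C@]2(C)O[C@@H](C=C2O[Si](C)(C)C)/C(CO[Si](C)(C)C(C)(C)C)=C\[C@H]2OC(=O)C(=C)[C@@H]21
F5 | step 19 | analogue of 25 with trimethylstannyl in place of iodine on C4 | O=C1C(=C)[C@H]([C@H](OC(=O)C(C)=C)C/C(C)=C/CCO)[C@@H](/C=C(\[Sn](C)(C)C)CO[Si](C)(C)C(C)(C)C)O1
F6 | step 19 | C3 aldehyde of F5 | O=C1C(=C)[C@H]([C@H](OC(=O)C(C)=C)C/C(C)=C/CC=O)[C@@H](/C=C(\[Sn](C)(C)C)CO[Si](C)(C)C(C)(C)C)O1
F7 | step 19 | C3 carboxylic acid of F5 | O=C1C(=C)[C@H]([C@H](OC(=O)C(C)=C)C/C(C)=C/CC(=O)O)[C@@H](/C=C(\[Sn](C)(C)C)CO[Si](C)(C)C(C)(C)C)O1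
F8 | step 19 | C3 acid chloride of F5 | O=C1C(=C)[C@H]([C@H](OC(=O)C(C)=C)C/C(C)=C/CC(=O)Cl)[C@@H](/C=C(\[Sn](C)(C)C)CO[Si](C)(C)C(C)(C)C)O1
F9 | step 21 | (1R,10R)-1,10-epoxy-3-hydroxy analogue of 29 (both C3 epimers, identical with F1) | C=C(C)C(=O)O[C@@H]1C[C@@]3(C)O[C@@H]3CC(O)/C(CO[Si](C)(C)C(C)(C)C)=C\[C@H]2OC(=O)C(=C)[C@@H]21
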